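**Retrosynthetic overview**
1. The C3–O ester bond is made last, from diol 20 and (2S,3R)-epoxy acid 23. The chlorohydrin comes from SN2 opening of the epoxy ester by HCl. The cis-3α,4α-diol comes from osmylation of a Δ3 alkene on the face opposite the C10 methyl.
2. Ring order: ring A is bought (3-methylcyclohexenone). A four-membered ring C5–C8–C9–C10 is fused to it by dichloroketene [2+2]. Ring B (C5–C6–C7–C8–C9–C10) grows out of this ring when C6=C7, already carrying C11–C13 and the C11 oxygen, is inserted into the C5–C8 bond.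
3. Enabling feature: C4 (carbinol carbon of ring A) and C8 (ketone of ring B) are 1,5-related through C5–C6–C7. With C4 at the ketone level, C5–C6 is a Michael bond. In bicyclo[4.2.0]octanedione 7 the same C4 ketone sits β to C8, so an alkoxide made at C8 breaks C5–C8 by retro-aldol.
4. Stereochemical relay: the CBS-set C4 carbinol controls quaternary C10 (anti [2+2]) and is then erased. C5 is set by equilibration next to the C4 ketone, C3 and C4 follow from C10 by osmylation, and C2′/C3′ come from Sharpless epoxidation.
5. C15 enters by enol triflate/methyl coupling at C4. The enone comes from Saegusa–Ito oxidation of the enolate trapped in the key step.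

Key step: step 8

Remark: eudesmane numbering (C1–C15) is used for all bicyclic compounds, and α means the face opposite the C10 methyl group. The configuration at C8 in 12, F1 and F2 and at C7 in F7 has no consequence, because both carbons become trigonal, and is left open in the SMILES.

Step 1
Reactants: 1 3-methylcyclohex-2-en-1-one
Product: 2 (S)-3-methylcyclohex-2-en-1-ol
Conditions: (R)-2-methyl-CBS-oxazaborolidine (10 mol %), catecholborane, toluene, −78 °C; aqueous work-up
Reagents that add atoms: none
Why: Corey–Bakshi–Shibata reduction; the oxazaborolidine binds the ketone with the alkenyl side as the large group and delivers hydride 1,2 to one face, which sets C4 as (S), the only source of absolute configuration for the core.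

Step 2
Reactants: 2 (S)-3-methylcyclohex-2-en-1-ol
Product: 3 (S)-tert-butyldimethyl[(3-methylcyclohex-2-en-1-yl)oxy]silane
Conditions: TBSCl, imidazole, DMF, rt
Reagents that add atoms: tert-butyldimethylsilyl chloride, CC(C)(C)[Si](C)(C)Cl
Why: Standard silylation that keeps the alcohol from being acylated by the ketene and turns it into a bulky shield for one alkene face; no stereocentre is touched.

Step 3
Reactants: 3 (S)-tert-butyldimethyl[(3-methylcyclohex-2-en-1-yl)oxy]silane
Product: 4 8,8-dichloro-5-(tert-butyldimethylsilyloxy)-1-methylbicyclo[4.2.0]octan-7-one (cis-fused; 4β-OTBS 5β-H 10β-CH3)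
Conditions: Cl3CCOCl, Zn–Cu couple, Et2O/DME, rt
Reagents that add atoms: trichloroacetyl chloride, ClC(Cl)(Cl)C(Cl)=O
Why: Ketene–alkene [2+2] cycloaddition; the ketene carbonyl carbon bonds to the less substituted C5 and the CCl2 carbon to C10, addition is suprafacial on the alkene (cis fusion), and approach anti to the allylic OTBS group sets quaternary C10 with its methyl on the OTBS face.

Step 4
Reactants: 4 8,8-dichloro-5-(tert-butyldimethylsilyloxy)-1-methylbicyclo[4.2.0]octan-7-one
Product: 5 5-(tert-butyldimethylsilyloxy)-1-methylbicyclo[4.2.0]octan-7-one (4β-OTBS 5β-H 10β-CH3)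
Conditions: Zn dust, NH4Cl, MeOH, rt
Reagents that add atoms: none
Why: Reductive dechlorination of an α,α-dichlorocyclobutanone through zinc enolates under nearly neutral conditions, which spare the silyl ether and the stereocentres.

Step 5
Reactants: 5 5-(tert-butyldimethylsilyloxy)-1-methylbicyclo[4.2.0]octan-7-one
Product: 6 5-hydroxy-1-methylbicyclo[4.2.0]octan-7-one (4β-OH 5β-H 10β-CH3)
Conditions: HF (48 % aq), MeCN, 0 °C
Reagents that add atoms: none
Why: Acidic desilylation is chosen because a basic fluoride source could expel the β-oxygen from the cyclobutanone by E1cB.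

Step 6
Reactants: 6 5-hydroxy-1-methylbicyclo[4.2.0]octan-7-one
Product: 7 (1S,6R)-6-methylbicyclo[4.2.0]octane-2,8-dione (5β-H 10β-CH3)
Conditions: Dess–Martin periodinane, CH2Cl2, 0 °C → rt
Reagents that add atoms: none
Why: Dess–Martin oxidation under non-basic conditions erases the C4 centre once it has set C10; C5 stays cis because a trans-fused four-membered ring is much more strained, and quaternary C10 cannot racemise.

Step 7
Reactants: 8 3-hydroxy-3-methylbutan-2-one; 9 2,4,6-triisopropylbenzenesulfonohydrazide
Product: 10 (E)-N′-(3-hydroxy-3-methylbutan-2-ylidene)-2,4,6-triisopropylbenzenesulfonohydrazide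
Conditions: MeOH, cat. HCl, rt
Reagents that add atoms: none
Why: Hydrazone condensation; the sulfonamide nitrogen settles anti to the bulky carbinol carbon and therefore syn to the methyl group that is to be deprotonated in the Shapiro reaction.

Step 8
Reactants: 7 (1S,6R)-6-methylbicyclo[4.2.0]octane-2,8-dione; 10 (E)-N′-(3-hydroxy-3-methylbutan-2-ylidene)-2,4,6-triisopropylbenzenesulfonohydrazide
Product: 15 8,11-bis(triethylsilyloxy)-15-noreudesm-7-en-4-one (cis-fused; 5β-H 10β-CH3), via dilithio vinyl reagent 11 (not isolated), via cyclobutanolate 12 (not isolated), via ring-opened enolate 13 (not isolated), via ring-closed dianion 14 (not isolated)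
Conditions: 10, n-BuLi (3.1 equiv), THF, −78 → 0 °C; then 7, −78 → 0 °C; then TESCl, Et3N, DMPU, −78 °C → rt
Reagents that add atoms: chlorotriethylsilane, CC[Si](CC)(CC)Cl
Why: Proposed new method: the Shapiro-derived reagent 11 adds 1,2 to the strained and more electrophilic cyclobutanone carbonyl C8 of 7, and because cyclobutanolate 12 carries the C4 ketone in the β-position, strain-driven retro-aldol cleavage of C5–C8 (the fragmentation step of the De Mayo reaction, the closest known reaction type) gives regiospecifically the C4(O)=C5 enolate 13 next to a newly unmasked α-substituted vinyl ketone. This enolate closes ring B by a 6-endo-trig (enolexo) intramolecular Michael addition of C5 to C6, so the four-membered ring C5–C8–C9–C10 has taken up C6 and C7 and become six-membered, and TESCl fixes the C7=C8 enolate and the C11 alkoxide of 14. C10 is not touched and keeps the configuration from step 3, the new centre C5 arises by stereoelectronically preferred axial attack anti to the axial C10 methyl and so gives cis-decalone 15 (corrected in step 9), and C7 and C8 stay trigonal. The step needs C8 over C4 in the addition (secured by the ring strain of the cyclobutanone), addition over deprotonation of C5–H (low temperature; enolisation would place a double bond at the fusion of the bicyclo[4.2.0]octane), and closure at C5 only (C3 cannot reach C6). The C11 oxygen travels as an alkoxide, which cannot leave by E1cB and cannot trigger loss of acetone as long as C8 is an enolate.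

Step 9
Reactants: 15 8,11-bis(triethylsilyloxy)-15-noreudesm-7-en-4-one (5β-H)
Product: 16 8,11-bis(triethylsilyloxy)-15-noreudesm-7-en-4-one (trans-fused; 5α-H 10β-CH3)
Conditions: DBU (0.5 equiv), toluene, 60 °C
Reagents that add atoms: none
Why: Epimerisation at C5 through the C4 enolate under thermodynamic control should favour the trans-decalone, in which the axial C10 methyl faces trigonal C4 and C8 instead of axial hydrogens; both silyl groups are inert to the amidine.

Step 10
Reactants: 16 8,11-bis(triethylsilyloxy)-15-noreudesm-7-en-4-one (5α-H)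
Product: 17 8,11-bis(triethylsilyloxy)-15-noreudesma-3,7-dien-4-yl trifluoromethanesulfonate (5α-H 10β-CH3)
Conditions: KHMDS, THF, −78 °C; PhNTf2, −78 → 0 °C
Reagents that add atoms: N-phenylbis(trifluoromethanesulfonimide), O=S(=O)(N(c1ccccc1)S(=O)(=O)C(F)(F)F)C(F)(F)F
Why: Kinetic deprotonation takes the unhindered C3 methylene and not the tertiary C5–H, and O-triflation fixes the Δ3 enol; C8 is masked as its silyl enol ether, so only one ketone can enolise and C5 is not disturbed.

Step 11
Reactants: 17 8,11-bis(triethylsilyloxy)-15-noreudesma-3,7-dien-4-yl trifluoromethanesulfonate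
Product: 18 8,11-bis(triethylsilyloxy)eudesma-3,7-diene (5α-H 10β-CH3)
Conditions: MeMgBr, Fe(acac)3 (5 mol %), THF/NMP, −30 → 0 °C
Reagents that add atoms: methylmagnesium bromide, C[Mg]Br
Why: Iron-catalysed Kumada-type cross-coupling of an alkenyl triflate with a methyl Grignard reagent brings in C15 with retention of the alkene position; silyl ether and silyl enol ether are inert.

Step 12
Reactants: 18 8,11-bis(triethylsilyloxy)eudesma-3,7-diene
Product: 19 11-(triethylsilyloxy)eudesma-3,6-dien-8-one (5α-H 10β-CH3)
Conditions: Pd(OAc)2 (1.1 equiv), MeCN, rt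
Reagents that add atoms: none
Why: Saegusa–Ito oxidation; the divalent palladium enolate at C7 can lose only a C6 hydrogen by β-hydride elimination because C11 bears none, and the near-neutral medium should leave the doubly allylic C5–H in place.

Step 13
Reactants: 19 11-(triethylsilyloxy)eudesma-3,6-dien-8-one
Product: 20 3α,4α-dihydroxy-11-(triethylsilyloxy)eudesm-6-en-8-one (5α-H 10β-CH3)
Conditions: OsO4 (2 mol %), NMO, acetone/H2O, 0 °C → rt
Reagents that add atoms: osmium tetroxide, O=[Os](=O)(=O)=O; N-methylmorpholine N-oxide, C[N+]1([O-])CCOCC1; water, O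
Why: Catalytic syn-dihydroxylation picks the electron-rich Δ3 alkene over the electron-poor, hindered enone and attacks the α face opposite the axial C10 methyl, which sets C3 and C4 together as the cis-3α,4α-diol with the C4 methyl β.

Step 14
Reactants: 21 (E)-2-methylbut-2-en-1-ol
Product: 22 [(2R,3R)-2,3-dimethyloxiran-2-yl]methanol
Conditions: Ti(OiPr)4 (10 mol %), D-(−)-diethyl tartrate (12 mol %), t-BuOOH, 4 Å molecular sieves, CH2Cl2, −20 °C
Reagents that add atoms: tert-butyl hydroperoxide, CC(C)(C)OO
Why: Sharpless asymmetric epoxidation; the D-tartrate complex delivers oxygen to the face that gives the (2R,3R)-epoxide, and the E geometry fixes the relative configuration of both centres.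

Step 15
Reactants: 22 [(2R,3R)-2,3-dimethyloxiran-2-yl]methanol
Product: 23 (2S,3R)-2,3-dimethyloxirane-2-carboxylic acid
Conditions: RuCl3·xH2O (2 mol %), NaIO4, MeCN/EtOAc/H2O, 0 °C → rt
Reagents that add atoms: sodium periodate, [Na+].[O-]I(=O)(=O)=O; water, O
Why: Ruthenium tetroxide oxidation of a primary epoxy alcohol to the glycidic acid leaves the epoxide and both centres untouched; only the CIP descriptor at C2 changes.

Step 16
Reactants: 20 3α,4α-dihydroxy-11-(triethylsilyloxy)eudesm-6-en-8-one; 23 (2S,3R)-2,3-dimethyloxirane-2-carboxylic acid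
Product: 25 3α-[(2S,3R)-2,3-dimethyloxirane-2-carbonyloxy]-4α-hydroxy-11-(triethylsilyloxy)eudesm-6-en-8-one, via mixed anhydride 24 (not isolated)
Conditions: 23, 2,4,6-trichlorobenzoyl chloride, Et3N, toluene, rt; then 20, DMAP, rt → 40 °C
Reagents that add atoms: none
Why: Yamaguchi esterification; DMAP transfers the less hindered epoxyacyl group of the mixed anhydride to the only secondary hydroxyl (C3), the tertiary C4 hydroxyl stays free, and no stereocentre is affected.

Step 17
Reactants: 25 3α-[(2S,3R)-2,3-dimethyloxirane-2-carbonyloxy]-4α-hydroxy-11-(triethylsilyloxy)eudesm-6-en-8-one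
Product: 26 3α-[(2R,3S)-3-chloro-2-hydroxy-2-methylbutanoyloxy]-4α,11-dihydroxyeudesm-6-en-8-one (target)
Conditions: HCl (2 M in Et2O), CH2Cl2, −20 → 0 °C
Reagents that add atoms: hydrogen chloride, Cl
Why: Chloride opens the protonated glycidic ester by SN2 at the secondary β-carbon C3′ (C2′ is tertiary and deactivated by the carbonyl) with inversion, which gives the (2′R,3′S)-chlorohydrin, and the same acid cleaves the tertiary TES ether.

**Compound list**

| No. | Name | SMILES | Role |
|---|---|---|---|
| 1 | 3-methylcyclohex-2-en-1-one | CC1=CC(=O)CCC1 | starting material |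
| 2 | (S)-3-methylcyclohex-2-en-1-ol | CC1=C[C@@H](O)CCC1 | intermediate |
| 3 | (S)-tert-butyldimethyl[(3-methylcyclohex-2-en-1-yl)oxy]silane | CC1=C[C@@H](O[Si](C)(C)C(C)(C)C)CCC1 | intermediate |
| 4 | 8,8-dichloro-5-(tert-butyldimethylsilyloxy)-1-methylbicyclo[4.2.0]octan-7-one (4β-OTBS, 5β-H, 10β-CH3) | C[C@]12CCC[C@H](O[Si](C)(C)C(C)(C)C)[C@H]1C(=O)C2(Cl)Cl | intermediate |
| 5 | 5-(tert-butyldimethylsilyloxy)-1-methylbicyclo[4.2.0]octan-7-one | C[C@]12CCC[C@H](O[Si](C)(C)C(C)(C)C)[C@H]1C(=O)C2 | intermediate |
| 6 | 5-hydroxy-1-methylbicyclo[4.2.0]octan-7-one | C[C@]12CCC[C@H](O)[C@H]1C(=O)C2 | intermediate |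
| 7 | (1S,6R)-6-methylbicyclo[4.2.0]octane-2,8-dione | C[C@]12CCCC(=O)[C@H]1C(=O)C2 | intermediate |
| 8 | 3-hydroxy-3-methylbutan-2-one | CC(=O)C(C)(C)O | starting material |
| 9 | 2,4,6-triisopropylbenzenesulfonohydrazide | CC(C)c1cc(C(C)C)c(S(=O)(=O)NN)c(C(C)C)c1 | starting material |
| 10 | (E)-trisylhydrazone of 8 | C/C(=N\NS(=O)(=O)c1c(C(C)C)cc(C(C)C)cc1C(C)C)C(C)(C)O | intermediate |
| 11 | lithium 3-lithio-2-methylbut-3-en-2-olate | [Li]C(=C)C(C)(C)O[Li] | intermediate |
| 12 | dilithium cyclobutanolate from addition of 11 to C8 of 7 | C[C@]12CCCC(=O)[C@H]1C(O[Li])(C(=C)C(C)(C)O[Li])C2 | intermediate |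
| 13 | ring-opened lithium C4(O)=C5 enolate with vinyl ketone side chain on C10 | C=C(C(=O)C[C@@]1(C)CCCC(O[Li])=C1)C(C)(C)O[Li] | intermediate |
| 14 | cis-decalone C7=C8 enolate / C11 alkoxide (dilithium) | C[C@]12CCCC(=O)[C@H]1CC(C(C)(C)O[Li])=C(O[Li])C2 | intermediate |
| 15 | 8,11-bis(triethylsilyloxy)-15-noreudesm-7-en-4-one, 5β-H (cis) | C[C@]12CCCC(=O)[C@H]1CC(C(C)(C)O[Si](CC)(CC)CC)=C(O[Si](CC)(CC)CC)C2 | intermediate |
| 16 | 8,11-bis(triethylsilyloxy)-15-noreudesm-7-en-4-one, 5α-H (trans) | C[C@]12CCCC(=O)[C@@H]1CC(C(C)(C)O[Si](CC)(CC)CC)=C(O[Si](CC)(CC)CC)C2 | intermediate |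
| 17 | Δ3 enol triflate of 16 | C[C@]12CCC=C(OS(=O)(=O)C(F)(F)F)[C@@H]1CC(C(C)(C)O[Si](CC)(CC)CC)=C(O[Si](CC)(CC)CC)C2 | intermediate |
| 18 | 8,11-bis(triethylsilyloxy)eudesma-3,7-diene | C[C@]12CCC=C(C)[C@@H]1CC(C(C)(C)O[Si](CC)(CC)CC)=C(O[Si](CC)(CC)CC)C2 | intermediate |
| 19 | 11-(triethylsilyloxy)eudesma-3,6-dien-8-one | C[C@]12CCC=C(C)[C@@H]1C=C(C(C)(C)O[Si](CC)(CC)CC)C(=O)C2 | intermediate |
| 20 | 3α,4α-dihydroxy-11-(triethylsilyloxy)eudesm-6-en-8-one | O[C@@H]1CC[C@]2(C)CC(=O)C(C(C)(C)O[Si](CC)(CC)CC)=C[C@H]2[C@]1(C)O | intermediate |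
| 21 | (E)-2-methylbut-2-en-1-ol | C/C=C(\C)CO | starting material |
| 22 | [(2R,3R)-2,3-dimethyloxiran-2-yl]methanol | C[C@H]1O[C@]1(C)CO | intermediate |
| 23 | (2S,3R)-2,3-dimethyloxirane-2-carboxylic acid | C[C@H]1O[C@]1(C)C(=O)O | intermediate |
| 24 | mixed anhydride of 23 with 2,4,6-trichlorobenzoic acid | C[C@H]1O[C@]1(C)C(=O)OC(=O)c1c(Cl)cc(Cl)cc1Cl | intermediate |
| 25 | 3α-epoxyacyl ester of 20 | C[C@H]1O[C@]1(C)C(=O)O[C@@H]1CC[C@]2(C)CC(=O)C(C(C)(C)O[Si](CC)(CC)CC)=C[C@H]2[C@]1(C)O | intermediate |
| 26 | 3α-[(2R,3S)-3-chloro-2-hydroxy-2-methylbutanoyloxy]-4α,11-dihydroxyeudesm-6-en-8-one | C[C@H](Cl)[C@](C)(O)C(=O)O[C@@H]1CC[C@]2(C)CC(=O)C(C(C)(C)O)=C[C@H]2[C@]1(C)O | target |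

Total step count: 17. Longest linear sequence: 14 (steps 1–6, 8–13, 16, 17).

**Steps most likely to fail**

**Step 8.**
- What may go wrong: the organolithium may deprotonate the 1,3-dicarbonyl C5–H or attack the C4 carbonyl instead of C8. The C11 oxygen function or acetone may be lost during the anionic cascade. O-silylation of the hindered enolate may stay incomplete.
- Fallback: it separates the events into known reactions, sets out from 5 and comes back at 15.
- Reagent 11 (from 10 and n-BuLi) is added to mono-ketone 5, which has one carbonyl group and no 1,3-dicarbonyl proton, to give the cyclobutanol silyl ether F1.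
- Aqueous HF gives the triol F2.
- Dess–Martin oxidation of the only secondary alcohol followed by Et3N brings about the retro-aldol opening known from De Mayo adducts and gives the open-chain enone diketone F3.
- TESOTf/2,6-lutidine gives its TES ether F4.
- KHMDS (slightly less than one equivalent, −78 → 0 °C, enolate equilibration) closes ring B by intramolecular Michael addition, and TESCl traps the enolate as 15.

**Step 3.**
- What may go wrong: poor facial selectivity of the ketene approach, which after step 6 would show up as loss of enantiomeric purity. Zinc salts may also ionise the allylic silyl ether.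
- Fallback: it sets out from 1 and comes back at 6.
- Irradiation of 1 with allene (head-to-head enone–allene [2+2] photocycloaddition) gives the racemic methylenecyclobutane ketone F5.
- CBS reduction with the (R)-oxazaborolidine converts both enantiomers under catalyst control into (S)-carbinols, which are two separable diastereomers.
- The diastereomer with the hydroxyl anti to the four-membered ring, the methylenecyclobutane alcohol F6, is ozonised (O3, then Me2S) to 6.

**Step 12.**
- What may go wrong: slow palladation of the hindered tetrasubstituted silyl enol ether, and a palladium hydride-mediated shift of the Δ3 alkene into conjugation.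
- Fallback: it sets out from 18 and comes back at 19.
- PhSeCl at −78 °C reacts with the silyl enol ether, which is far more nucleophilic than the Δ3 alkene, to give the α-phenylselanyl ketone F7.
- H2O2/pyridine forms the selenoxide, and its syn elimination can only take a C6 hydrogen, which gives 19.

**Further compounds**
F1 | step 8 | 5-(tert-butyldimethylsilyloxy)-7-(3-hydroxy-3-methylbut-1-en-2-yl)-1-methylbicyclo[4.2.0]octan-7-ol | C[C@]12CCC[C@H](O[Si](C)(C)C(C)(C)C)[C@H]1C(O)(C(=C)C(C)(C)O)C2
F2 | step 8 | 7-(3-hydroxy-3-methylbut-1-en-2-yl)-1-methylbicyclo[4.2.0]octane-5,7-diol | C[C@]12CCC[C@H](O)[C@H]1C(O)(C(=C)C(C)(C)O)C2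
F3 | step 8 | 3-[3-(2-hydroxypropan-2-yl)-2-oxobut-3-en-1-yl]-3-methylcyclohexan-1-one (C10 as in 7) | C=C(C(=O)C[C@@]1(C)CCCC(=O)C1)C(C)(C)O
F4 | step 8 | triethylsilyl ether of F3 | C=C(C(=O)C[C@@]1(C)CCCC(=O)C1)C(C)(C)O[Si](CC)(CC)CC
F5 | step 3 | (±)-6-methyl-8-methylenebicyclo[4.2.0]octan-2-one (cis-fused; needed enantiomer drawn) | C[C@]12CCCC(=O)[C@H]1C(=C)C2
F6 | step 3 | 6-methyl-8-methylenebicyclo[4.2.0]octan-2-ol (4β-OH, 5β-H, 10β-CH3) | C[C@]12CCC[C@H](O)[C@H]1C(=C)C2
F7 | step 12 | 7-(phenylselanyl)-11-(triethylsilyloxy)eudesm-3-en-8-one | C[C@]12CCC=C(C)[C@@H]1CC([Se]c1ccccc1)(C(C)(C)O[Si](CC)(CC)CC)C(=O)C2
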